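**Remark on the chemistry:** the target is the meso (2R,3S,4R,5S) isomer, with a mirror plane through O1 and the midpoint of C3–C4. The chiral intermediates are therefore made as racemates (one enantiomer is drawn, prefix rac-), and both enantiomers lead to the same single stereoisomer.

## Retrosynthetic overview

- Target 17 is a tetrahydrofuran (O1, C2–C5) with aryl groups at C2 and C5, each trans to the neighbouring CH2OAc, and C3/C4 cis. The strategy rests on the chain C5(Ar)–C4–C3–C2, which is closed into the ring only through O1: removing O1 and joining C2 to C5 leaves a 2-aryl-3,4-cis-disubstituted cyclobutanone.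
- End game: 17 from the benzyl/TBS-protected tetrahydrofuran 14 by desilylation, acetylation and hydrogenolysis. The C2–aryl bond comes from Friedel–Crafts arylation of the oxocarbenium ion of lactol acetate 12 with catechol dibenzyl ether 13.
- Oxygen heterocycle (second ring formed): lactone 10 from Baeyer–Villiger insertion of oxygen into the C1–C2 bond of cyclobutanone 9, which makes the O1–C5 bond.
- Carbocycle (first ring formed): 9 from a keteniminium [2+2] of arylacetamide 3 with the (Z)-bis-silyl ether 5, followed by equilibration at C2. Amide 3 comes from acid 1 and alkene 5 from diol 4.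

Key step: step 5

## Route

Step 1
Reactants: 1 2-(3,4-dihydroxyphenyl)acetic acid
Product: 2 benzyl 2-[3,4-bis(benzyloxy)phenyl]acetate
Conditions: BnBr (3.5 equiv), K2CO3 (4 equiv), DMF, 60 °C, N2
Reagents that add atoms: benzyl bromide, BrCc1ccccc1
Why: Williamson-type O-alkylation of both phenoxides and of the carboxylate by a reactive benzylic halide under carbonate, with no stereocentre involved.

Step 2
Reactants: 2 benzyl 2-[3,4-bis(benzyloxy)phenyl]acetate
Product: 3 2-[3,4-bis(benzyloxy)phenyl]-1-(pyrrolidin-1-yl)ethan-1-one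
Conditions: pyrrolidine (5 equiv), TBD (20 mol%), neat, 75 °C
Reagents that add atoms: pyrrolidine, C1CCNC1
Why: Guanidine-catalysed aminolysis of an unhindered arylacetic ester by a strongly nucleophilic secondary amine, leaving the aryl benzyl ethers untouched.

Step 3
Reactants: 4 (Z)-but-2-ene-1,4-diol
Product: 5 (Z)-1,4-bis(tert-butyldimethylsilyloxy)but-2-ene
Conditions: TBSCl (2.2 equiv), imidazole (4.4 equiv), DMF, 0 °C → rt
Reagents that add atoms: tert-butyldimethylsilyl chloride, CC(C)(C)[Si](C)(C)Cl
Why: Standard imidazole-mediated silylation of two primary alcohols, which does not affect the Z geometry of the alkene.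

Step 4
Reactants: 3 2-[3,4-bis(benzyloxy)phenyl]-1-(pyrrolidin-1-yl)ethan-1-one; 5 (Z)-1,4-bis(tert-butyldimethylsilyloxy)but-2-ene (3 equiv)
Product: 9 rac-2-[3,4-bis(benzyloxy)phenyl]-3,4-cis-bis(tert-butyldimethylsilyloxymethyl)cyclobutan-1-one (aryl trans to the C3 substituent), via keteniminium triflate 6 (not isolated), via cyclobutaniminium triflate 7 (not isolated), via cyclobutanone C2-epimer mixture 8 (not isolated)
Conditions: Tf2O (1.1 equiv), ClCH2CH2Cl, −20 °C; then 5, 2,4,6-collidine (1.2 equiv), −20 → 60 °C; then sat. aq NaHCO3, rt; then Et3N, CH2Cl2, rt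
Reagents that add atoms: water, O
Why: Ghosez keteniminium–alkene [2+2] cycloaddition, in which the aldoketeniminium salt from amide activation adds to the cis-alkene with retention of alkene geometry (C3/C4 cis); hydrolysis then releases the ketone, and Et3N equilibrates only the acidic benzylic C2–H so that the aryl group ends up trans to the C3 substituent while the far less acidic C4–H is untouched.

Step 5
Reactants: 9 rac-2-[3,4-bis(benzyloxy)phenyl]-3,4-cis-bis(tert-butyldimethylsilyloxymethyl)cyclobutan-1-one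
Product: 10 rac-5-[3,4-bis(benzyloxy)phenyl]-3,4-cis-bis(tert-butyldimethylsilyloxymethyl)dihydrofuran-2(3H)-one (aryl trans to the C4 substituent)
Conditions: mCPBA (1.3 equiv), NaHCO3 (3 equiv), CH2Cl2, 0 °C
Reagents that add atoms: meta-chloroperoxybenzoic acid, O=C(OO)c1cccc(Cl)c1
Why: Baeyer–Villiger oxidation, in which the peracid adds to the strained carbonyl of 9 to give the Criegee adduct and the C1–C2 bond anti-periplanar to the breaking O–O bond shifts from carbon to oxygen with loss of 3-chlorobenzoate. The closest known reaction type is the peracid or peroxide ring expansion of 2-arylcyclobutanones to 5-aryl-γ-butyrolactones. The five-membered lactone is not closed by a cyclisation but arises by one-atom ring expansion of the four-membered ketone, oxygen being inserted between C1 and C2 to create the O1–C5 bond, and relief of ring strain should make the step fast at 0 °C. No new stereocentre is formed: C2 migrates with retention because the shift is suprafacial, and C3 and C4 are not touched, so the aryl-trans, C3/C4-cis triad of 9 is carried unchanged into 10. The step needs regioselective migration of C2 over C4, which is secured by the benzylic, p-alkoxyaryl-substituted character of C2 (it supports the developing positive charge far better than C4, which is further deactivated by its β-silyloxy group). It also needs the ketone to react in preference to the electron-rich rings and C4 not to enolise, which the low temperature, the bicarbonate buffer and the high reactivity of cyclobutanones toward peracids should provide.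

Step 6
Reactants: 10 rac-5-[3,4-bis(benzyloxy)phenyl]-3,4-cis-bis(tert-butyldimethylsilyloxymethyl)dihydrofuran-2(3H)-one
Product: 12 rac-5-[3,4-bis(benzyloxy)phenyl]-3,4-cis-bis(tert-butyldimethylsilyloxymethyl)tetrahydrofuran-2-yl acetate (anomer mixture), via aluminium hemiacetal 11 (not isolated)
Conditions: DIBAL-H (1.2 equiv), CH2Cl2, −78 °C; then pyridine, DMAP, Ac2O, −78 → 0 °C
Reagents that add atoms: acetic anhydride, CC(=O)OC(C)=O
Why: Rychnovsky reductive acetylation, in which DIBAL-H adds once to the lactone at −78 °C and the tetrahedral aluminium hemiacetal is acetylated in the flask before it can collapse, so over-reduction is avoided; the anomeric centre formed is erased in step 7.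

Step 7
Reactants: 12 rac-5-[3,4-bis(benzyloxy)phenyl]-3,4-cis-bis(tert-butyldimethylsilyloxymethyl)tetrahydrofuran-2-yl acetate; 13 1,2-bis(benzyloxy)benzene (2 equiv)
Product: 14 (2R,3S,4R,5S)-2,5-bis[3,4-bis(benzyloxy)phenyl]-3,4-bis(tert-butyldimethylsilyloxymethyl)tetrahydrofuran (meso)
Conditions: BF3·OEt2 (1.5 equiv), CH2Cl2, −78 → −30 °C
Reagents that add atoms: none
Why: Lewis-acid-mediated Friedel–Crafts C-arylation of a cyclic oxocarbenium ion, as used for 2,5-diaryl-tetrahydrofuran lignans: BF3 ionises the anomeric acetate and the catechol diether attacks through the position para to a benzyloxy group on the ring face opposite the two cis CH2OTBS groups, which sets C2 with the aryl trans to C3, and any reversible benzylic ionisation should lead to the same, most stable isomer.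

Step 8
Reactants: 14 (2R,3S,4R,5S)-2,5-bis[3,4-bis(benzyloxy)phenyl]-3,4-bis(tert-butyldimethylsilyloxymethyl)tetrahydrofuran
Product: 15 [(2R,3S,4R,5S)-2,5-bis[3,4-bis(benzyloxy)phenyl]tetrahydrofuran-3,4-diyl]dimethanol (meso)
Conditions: TBAF (2.5 equiv), THF, 0 °C → rt
Reagents that add atoms: none
Why: Fluoride-driven cleavage of the two primary silyl ethers, under which the benzyl ethers and the tetrahydrofuran stereocentres are inert.

Step 9
Reactants: 15 [(2R,3S,4R,5S)-2,5-bis[3,4-bis(benzyloxy)phenyl]tetrahydrofuran-3,4-diyl]dimethanol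
Product: 16 [(2R,3S,4R,5S)-2,5-bis[3,4-bis(benzyloxy)phenyl]tetrahydrofuran-3,4-diyl]bis(methylene) diacetate (meso)
Conditions: Ac2O, pyridine, DMAP (cat.), CH2Cl2, rt
Reagents that add atoms: acetic anhydride, CC(=O)OC(C)=O
Why: DMAP-catalysed acylation of two unhindered primary alcohols, with no stereocentre affected.

Step 10
Reactants: 16 [(2R,3S,4R,5S)-2,5-bis[3,4-bis(benzyloxy)phenyl]tetrahydrofuran-3,4-diyl]bis(methylene) diacetate
Product: 17 [(2R,3S,4R,5S)-2,5-bis(3,4-dihydroxyphenyl)tetrahydrofuran-3,4-diyl]bis(methylene) diacetate (meso target, CNP0416169.1)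
Conditions: H2 (1 atm), 10% Pd/C, EtOAc, rt, reaction stopped when the benzyl ethers are consumed; work-up under N2
Reagents that add atoms: none
Why: Catalytic hydrogenolysis of aryl benzyl ethers is much faster than cleavage of the ring benzylic C–O bonds under neutral conditions at 1 atm, and the acetates are stable, so the four phenols should be freed without touching the ring.

## Compound list

1 | 2-(3,4-dihydroxyphenyl)acetic acid | OC(=O)Cc1ccc(O)c(O)c1 | starting material
2 | benzyl 2-[3,4-bis(benzyloxy)phenyl]acetate | O=C(Cc1ccc(OCc2ccccc2)c(OCc2ccccc2)c1)OCc1ccccc1 | intermediate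
3 | 2-[3,4-bis(benzyloxy)phenyl]-1-(pyrrolidin-1-yl)ethan-1-one | O=C(Cc1ccc(OCc2ccccc2)c(OCc2ccccc2)c1)N1CCCC1 | intermediate
4 | (Z)-but-2-ene-1,4-diol | OC/C=C\CO | starting material
5 | (Z)-1,4-bis(tert-butyldimethylsilyloxy)but-2-ene | CC(C)(C)[Si](C)(C)OC/C=C\CO[Si](C)(C)C(C)(C)C | intermediate
6 | 1-{2-[3,4-bis(benzyloxy)phenyl]ethenylidene}pyrrolidin-1-ium trifluoromethanesulfonate (keteniminium triflate, formed in the flask) | [O-]S(=O)(=O)C(F)(F)F.C(=C=[N+]1CCCC1)c1ccc(OCc2ccccc2)c(OCc2ccccc2)c1 | intermediate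
7 | 1-{2-[3,4-bis(benzyloxy)phenyl]-3,4-cis-bis(tert-butyldimethylsilyloxymethyl)cyclobutylidene}pyrrolidin-1-ium trifluoromethanesulfonate (rac, mixture at C2, formed in the flask) | [O-]S(=O)(=O)C(F)(F)F.C1CC[N+](C1)=C1C(c2ccc(OCc3ccccc3)c(OCc3ccccc3)c2)[C@@H](CO[Si](C)(C)C(C)(C)C)[C@H]1CO[Si](C)(C)C(C)(C)C | intermediate
8 | rac-2-[3,4-bis(benzyloxy)phenyl]-3,4-cis-bis(tert-butyldimethylsilyloxymethyl)cyclobutan-1-one as C2-epimer mixture (formed in the flask) | O=C1C(c2ccc(OCc3ccccc3)c(OCc3ccccc3)c2)[C@@H](CO[Si](C)(C)C(C)(C)C)[C@H]1CO[Si](C)(C)C(C)(C)C | intermediate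
9 | rac-2-[3,4-bis(benzyloxy)phenyl]-3,4-cis-bis(tert-butyldimethylsilyloxymethyl)cyclobutan-1-one, aryl trans to the C3 substituent | O=C1[C@H](c2ccc(OCc3ccccc3)c(OCc3ccccc3)c2)[C@@H](CO[Si](C)(C)C(C)(C)C)[C@H]1CO[Si](C)(C)C(C)(C)C | intermediate
10 | rac-5-[3,4-bis(benzyloxy)phenyl]-3,4-cis-bis(tert-butyldimethylsilyloxymethyl)dihydrofuran-2(3H)-one, aryl trans to the C4 substituent | O=C1O[C@H](c2ccc(OCc3ccccc3)c(OCc3ccccc3)c2)[C@@H](CO[Si](C)(C)C(C)(C)C)[C@H]1CO[Si](C)(C)C(C)(C)C | intermediate
11 | {rac-5-[3,4-bis(benzyloxy)phenyl]-3,4-cis-bis(tert-butyldimethylsilyloxymethyl)tetrahydrofuran-2-yl}oxy-diisobutylaluminium (aluminium hemiacetal, formed in the flask) | CC(C)C[Al](CC(C)C)OC1O[C@H](c2ccc(OCc3ccccc3)c(OCc3ccccc3)c2)[C@@H](CO[Si](C)(C)C(C)(C)C)[C@H]1CO[Si](C)(C)C(C)(C)C | intermediate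
12 | rac-5-[3,4-bis(benzyloxy)phenyl]-3,4-cis-bis(tert-butyldimethylsilyloxymethyl)tetrahydrofuran-2-yl acetate (anomer mixture) | CC(=O)OC1O[C@H](c2ccc(OCc3ccccc3)c(OCc3ccccc3)c2)[C@@H](CO[Si](C)(C)C(C)(C)C)[C@H]1CO[Si](C)(C)C(C)(C)C | intermediate
13 | 1,2-bis(benzyloxy)benzene | C(Oc1ccccc1OCc1ccccc1)c1ccccc1 | starting material
14 | (2R,3S,4R,5S)-2,5-bis[3,4-bis(benzyloxy)phenyl]-3,4-bis(tert-butyldimethylsilyloxymethyl)tetrahydrofuran (meso) | CC(C)(C)[Si](C)(C)OC[C@@H]1[C@H](CO[Si](C)(C)C(C)(C)C)[C@@H](c2ccc(OCc3ccccc3)c(OCc3ccccc3)c2)O[C@H]1c1ccc(OCc2ccccc2)c(OCc2ccccc2)c1 | intermediate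
15 | [(2R,3S,4R,5S)-2,5-bis[3,4-bis(benzyloxy)phenyl]tetrahydrofuran-3,4-diyl]dimethanol (meso) | OC[C@@H]1[C@H](CO)[C@@H](c2ccc(OCc3ccccc3)c(OCc3ccccc3)c2)O[C@H]1c1ccc(OCc2ccccc2)c(OCc2ccccc2)c1 | intermediate
16 | [(2R,3S,4R,5S)-2,5-bis[3,4-bis(benzyloxy)phenyl]tetrahydrofuran-3,4-diyl]bis(methylene) diacetate (meso) | CC(=O)OC[C@@H]1[C@H](COC(C)=O)[C@@H](c2ccc(OCc3ccccc3)c(OCc3ccccc3)c2)O[C@H]1c1ccc(OCc2ccccc2)c(OCc2ccccc2)c1 | intermediate
17 | [(2R,3S,4R,5S)-2,5-bis(3,4-dihydroxyphenyl)tetrahydrofuran-3,4-diyl]bis(methylene) diacetate (meso) | CC(=O)OC[C@@H]1[C@H](COC(C)=O)[C@@H](c2ccc(O)c(O)c2)O[C@H]1c1ccc(O)c(O)c1 | target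

## Step count

Total steps: 10.
Longest linear sequence: 9 steps (1 → 2 → 3 → 9 → 10 → 12 → 14 → 15 → 16 → 17, i.e. steps 1, 2, 4–10). Step 3 is the one-step side branch that supplies 5.

## Steps most likely to fail

**Step 4 (keteniminium [2+2]).** The alkene is inductively deactivated by two allylic oxygens and flanked by two bulky silyloxymethyl groups. The keteniminium ion could therefore be consumed faster by Friedel–Crafts-type attack on the electron-rich benzyloxyarene of a second molecule, or by the ether oxygens, than by cycloaddition. The collidinium triflate formed could also strip silyl groups at 60 °C.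

Fallback, from 5 and returning at 8 (and so at 9): the four-membered ring is built without the aryl group, which is attached afterwards.
- Dichloroketene F1, generated from trichloroacetyl chloride with Zn–Cu in Et2O/DME, should add to 5 to give rac-2,2-dichloro-3,4-cis-bis(tert-butyldimethylsilyloxymethyl)cyclobutan-1-one F2.
- Zinc in methanolic NH4Cl should remove both chlorines to give rac-cis-2,3-bis(tert-butyldimethylsilyloxymethyl)cyclobutan-1-one F3.
- Kinetic deprotonation at the unsubstituted CH2 (LDA, THF, −78 °C) and trapping with PhNTf2 should give rac-3,4-cis-bis(tert-butyldimethylsilyloxymethyl)cyclobut-1-en-1-yl trifluoromethanesulfonate F4.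
- Suzuki coupling with [3,4-bis(benzyloxy)phenyl]boronic acid (Pd(PPh3)4, aq K2CO3, dioxane) should give rac-1-[3,4-bis(benzyloxy)phenyl]-3,4-cis-bis(tert-butyldimethylsilyloxymethyl)cyclobut-1-ene F5.
- Hydroboration–oxidation (BH3·THF; then NaOH, H2O2), with boron going to the non-benzylic carbon on the face away from the two side chains, should give rac-2-[3,4-bis(benzyloxy)phenyl]-3,4-cis-bis(tert-butyldimethylsilyloxymethyl)cyclobutan-1-ol F6.
- Dess–Martin oxidation should then give the cyclobutanone as its cis-aryl C2 epimer, a component of 8, which the Et3N treatment of step 4 converts into 9.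

**Step 5 (Baeyer–Villiger, key step).** Migration of C4 could compete and give the regioisomeric lactone. The peracid could attack the electron-rich rings. The acidic by-product could ionise the newly formed p-alkoxybenzylic acyloxy centre and scramble C5.

Fallback, from 9 and returning at 14: photochemical ring expansion in place of peracid oxidation.
- Irradiation of 9 (medium-pressure Hg lamp, Pyrex filter, MeOH, solid NaHCO3) should cleave the C1–C2 bond on the benzylic side. The acyl–benzyl biradical recloses on oxygen to an oxacarbene, which inserts into the O–H bond of methanol.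
- The product would be rac-5-[3,4-bis(benzyloxy)phenyl]-2-methoxy-3,4-cis-bis(tert-butyldimethylsilyloxymethyl)tetrahydrofuran F7 (anomer mixture), with the same O1–C5 bond and the same configuration at C3, C4 and C5.
- This methyl acetal is an oxocarbenium precursor equivalent to 12. Under the conditions of step 7 with 13 it should give 14 directly, so steps 5 and 6 are bypassed.

**Step 7 (Friedel–Crafts C-arylation).** Facial discrimination at the oxocarbenium carbon could be insufficient. The Lewis acid could ionise the C5 benzylic C–O bond, leading to ring-opened arene adducts. The silyl ethers could be cleaved by BF3 before arylation is complete.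

Fallback, from 10 and returning at 14: nucleophilic aryl addition and cyclodehydration in place of electrophilic aromatic substitution.
- DIBAL-H (CH2Cl2, −78 °C, aqueous Rochelle-salt work-up) should give the lactol rac-5-[3,4-bis(benzyloxy)phenyl]-3,4-cis-bis(tert-butyldimethylsilyloxymethyl)tetrahydrofuran-2-ol F8.
- [3,4-Bis(benzyloxy)phenyl]magnesium bromide F9, made from 4-bromo-1,2-bis(benzyloxy)benzene and magnesium in THF, should add to the open hydroxy-aldehyde form to give rac-1,4-bis[3,4-bis(benzyloxy)phenyl]-2,3-bis(tert-butyldimethylsilyloxymethyl)butane-1,4-diol F10 (epimers at the new carbinol).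
- MsCl/Et3N (CH2Cl2, 0 °C) should then close the ring through the p-alkoxybenzylic cation. The remaining hydroxyl captures it on the face that puts the aryl trans to its neighbouring side chain, so both carbinol epimers should converge on 14.

## Further compounds

F1 | step 4 | dichloroketene | ClC(Cl)=C=O
F2 | step 4 | rac-2,2-dichloro-3,4-cis-bis(tert-butyldimethylsilyloxymethyl)cyclobutan-1-one | O=C1C(Cl)(Cl)[C@@H](CO[Si](C)(C)C(C)(C)C)[C@H]1CO[Si](C)(C)C(C)(C)C
F3 | step 4 | rac-cis-2,3-bis(tert-butyldimethylsilyloxymethyl)cyclobutan-1-one | O=C1C[C@@H](CO[Si](C)(C)C(C)(C)C)[C@H]1CO[Si](C)(C)C(C)(C)C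
F4 | step 4 | rac-3,4-cis-bis(tert-butyldimethylsilyloxymethyl)cyclobut-1-en-1-yl trifluoromethanesulfonate | FC(F)(F)S(=O)(=O)OC1=C[C@@H](CO[Si](C)(C)C(C)(C)C)[C@H]1CO[Si](C)(C)C(C)(C)C
F5 | step 4 | rac-1-[3,4-bis(benzyloxy)phenyl]-3,4-cis-bis(tert-butyldimethylsilyloxymethyl)cyclobut-1-ene | C1(c2ccc(OCc3ccccc3)c(OCc3ccccc3)c2)=C[C@@H](CO[Si](C)(C)C(C)(C)C)[C@H]1CO[Si](C)(C)C(C)(C)C
F6 | step 4 | rac-2-[3,4-bis(benzyloxy)phenyl]-3,4-cis-bis(tert-butyldimethylsilyloxymethyl)cyclobutan-1-ol (hydroxyl trans to aryl, aryl cis to the C3 substituent) | [C@H]1(c2ccc(OCc3ccccc3)c(OCc3ccccc3)c2)[C@H](O)[C@@H](CO[Si](C)(C)C(C)(C)C)[C@H]1CO[Si](C)(C)C(C)(C)C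
F7 | step 5 | rac-5-[3,4-bis(benzyloxy)phenyl]-2-methoxy-3,4-cis-bis(tert-butyldimethylsilyloxymethyl)tetrahydrofuran (anomer mixture) | COC1O[C@H](c2ccc(OCc3ccccc3)c(OCc3ccccc3)c2)[C@@H](CO[Si](C)(C)C(C)(C)C)[C@H]1CO[Si](C)(C)C(C)(C)C
F8 | step 7 | rac-5-[3,4-bis(benzyloxy)phenyl]-3,4-cis-bis(tert-butyldimethylsilyloxymethyl)tetrahydrofuran-2-ol (anomer mixture) | OC1O[C@H](c2ccc(OCc3ccccc3)c(OCc3ccccc3)c2)[C@@H](CO[Si](C)(C)C(C)(C)C)[C@H]1CO[Si](C)(C)C(C)(C)C
F9 | step 7 | [3,4-bis(benzyloxy)phenyl]magnesium bromide | Br[Mg]c1ccc(OCc2ccccc2)c(OCc2ccccc2)c1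
F10 | step 7 | rac-1,4-bis[3,4-bis(benzyloxy)phenyl]-2,3-bis(tert-butyldimethylsilyloxymethyl)butane-1,4-diol (epimers at the new carbinol) | O[C@H](c1ccc(OCc2ccccc2)c(OCc2ccccc2)c1)[C@@H](CO[Si](C)(C)C(C)(C)C)[C@@H](CO[Si](C)(C)C(C)(C)C)C(O)c1ccc(OCc2ccccc2)c(OCc2ccccc2)c1
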